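**Plan**

- Retrosynthesis: the five benzyl ethers come off last. Both bonds at the pentanoyl carbonyl carbon of ring A (aryl–C(=O) and C(=O)–butyl) are then cut, giving an aryl iodide, CO and B-butyl-9-BBN.
- Behind the iodide, the C–I bond and the five O–benzyl bonds are removed, and the CH2–ring A bond is cut to 2-methylphloroglucinol and the Mannich base of aspidinol (ring B). Aspidinol comes from 2-methylphloroglucinol by C-butanoylation and 4-O-methylation.
- Forward: ring B is elaborated first, joined to ring A through an ortho-quinone methide, ring A is iodinated and the phenols benzylated, and the pentanoyl chain is assembled last. Both benzene rings are bought; no ring is formed.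
- Enabling feature: the pentanoyl-bearing carbon of ring A lies between two oxygen-bearing ring carbons and is the only ring carbon of the dimer that still carries hydrogen. It alone can be iodinated, and the ketone can then be built under basic, acid-free palladium catalysis that leaves the acid-labile CH2 bridge between rings A and B in place.
- Stereochemistry: the target has no stereocentre and no stereogenic double bond, so nothing has to be set.

Key step: step 8

Remark: the target is treated as the fully aromatic phenol–ketone tautomer drawn in its SMILES; the alkylborane 12 is used as its THF solution.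

**Route**

Step 1
Reactants: 1 2-methylphloroglucinol (2-methylbenzene-1,3,5-triol); 2 butanoyl chloride
Product: 3 1-(2,4,6-trihydroxy-3-methylphenyl)butan-1-one
Conditions: AlCl3 (4 equiv), PhNO2–CH2Cl2, 0 °C to 50 °C; then cold 1 M HCl
Reagents that add atoms: none
Why: Friedel–Crafts C-acylation of the electron-rich triol, in which the two free ring carbons of 1 are equivalent and the first acyl group deactivates the ring against a second.

Step 2
Reactants: 3 1-(2,4,6-trihydroxy-3-methylphenyl)butan-1-one
Product: 4 1-(2,6-dihydroxy-4-methoxy-3-methylphenyl)butan-1-one (aspidinol)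
Conditions: Me2SO4 (1.0 equiv), K2CO3 (1.0 equiv), acetone, rt to reflux
Reagents that add atoms: dimethyl sulfate, COS(=O)(=O)OC
Why: Williamson O-methylation, expected at the 4-OH because it is para to the ketone (most acidic) and the only hydroxyl that cannot chelate the carbonyl, so one equivalent of methylating agent should stop there.

Step 3
Reactants: 4 aspidinol
Product: 5 1-{3-[(dimethylamino)methyl]-2,6-dihydroxy-4-methoxy-5-methylphenyl}butan-1-one
Conditions: 37% aq. CH2O, 40% aq. Me2NH, EtOH, 0 °C to rt
Reagents that add atoms: formaldehyde, C=O; dimethylamine, CNC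
Why: phenol Mannich reaction at the single ring carbon of 4 that bears hydrogen, which is ortho to a free hydroxyl.

Step 4
Reactants: 5 Mannich base of aspidinol; 1 2-methylphloroglucinol (4 equiv)
Product: 7 1-{2,6-dihydroxy-4-methoxy-3-methyl-5-[(2,4,6-trihydroxy-3-methylphenyl)methyl]phenyl}butan-1-one, via ortho-quinone methide 6 (not isolated)
Conditions: dioxane, 100 °C, argon
Reagents that add atoms: none
Why: thermal elimination of dimethylamine from the phenolic Mannich base gives the ortho-quinone methide, which is trapped by conjugate addition (Friedel–Crafts-type alkylation) of 1 at one of its two equivalent free carbons; ring B has no free carbon and cannot homodimerise, and the excess of 1 suppresses a second alkylation of ring A.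

Step 5
Reactants: 7 diarylmethane pentaphenol
Product: 8 1-{2,6-dihydroxy-4-methoxy-3-methyl-5-[(2,4,6-trihydroxy-3-iodo-5-methylphenyl)methyl]phenyl}butan-1-one
Conditions: NIS (1.0 equiv), THF, −40 °C to 0 °C, dark
Reagents that add atoms: N-iodosuccinimide, O=C1CCC(=O)N1I
Why: electrophilic aromatic iodination at the only C–H of the dimer, which sits between two hydroxyls on the electron-rich ring A, while ring B is fully substituted and the neutral succinimide by-product leaves the bridge alone.

Step 6
Reactants: 8 ring A iodide pentaphenol
Product: 9 1-[2,6-bis(benzyloxy)-4-methoxy-3-methyl-5-{[2,4,6-tris(benzyloxy)-3-iodo-5-methylphenyl]methyl}phenyl]butan-1-one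
Conditions: BnBr (7.5 equiv), K2CO3 (10 equiv), DMF, 60 °C, argon, dark
Reagents that add atoms: benzyl bromide, BrCc1ccccc1
Why: Williamson etherification of all five phenols in a polar aprotic solvent that favours O-alkylation, made cleaner because iodine already occupies the last ring carbon, so C-benzylation could occur only with loss of aromaticity.

Step 7
Reactants: 10 but-1-ene; 11 9-borabicyclo[3.3.1]nonane
Product: 12 9-butyl-9-borabicyclo[3.3.1]nonane
Conditions: 9-BBN (0.5 M in THF), but-1-ene (excess, condensed), 0 °C to rt; solution used directly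
Reagents that add atoms: none
Why: anti-Markovnikov hydroboration of a terminal alkene, in which 9-BBN places boron on the terminal carbon to give the primary alkylborane.

Step 8
Reactants: 9 pentabenzyl ring A iodide; 13 carbon monoxide; 12 9-butyl-9-borabicyclo[3.3.1]nonane
Product: 14 1-[2,4,6-tris(benzyloxy)-3-{[2,4-bis(benzyloxy)-3-butanoyl-6-methoxy-5-methylphenyl]methyl}-5-methylphenyl]pentan-1-one
Conditions: PdCl2(dppf) (10 mol%), K3PO4 (3 equiv), CO (5 bar), dioxane, 80 °C
Reagents that add atoms: none
Why: Carbonylative Suzuki–Miyaura coupling: zerovalent palladium (formed from PdCl2(dppf) and the borane) inserts into the C–I bond of 9, CO binds and migrates to give an aroyl complex of divalent palladium, the phosphate-activated borane 12 hands over its primary butyl group, and reductive elimination forms the carbonyl–butyl bond and frees the catalyst. The closest known reaction type is the palladium-catalysed three-component ketone synthesis from aryl iodides, CO and B-alkyl-9-BBN reagents, applied here to a hexasubstituted iodide with two ortho benzyloxy groups. No ring is closed and no stereocentre is created, so neither a mode of closure nor a stereocontrol element is involved. The selectivity required is ketone formation over direct aryl–butyl coupling, β-hydride loss and hydrodeiodination; the two flanking benzyloxy groups retard transmetalation at the crowded arylpalladium while CO insertion relieves that crowding, and CO pressure with sparingly soluble K3PO4 keeps insertion ahead of butyl transfer. The wide bite angle of dppf then favours fast reductive elimination from the acyl(butyl) complex. The medium is basic and free of Brønsted or Lewis acid, so the CH2 bridge cannot migrate and the ring B ketone and the benzyl ethers are spectators.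

Step 9
Reactants: 14 pentabenzyl ether of the target
Product: 15 1-[3-(3-butanoyl-2,4-dihydroxy-6-methoxy-5-methylbenzyl)-2,4,6-trihydroxy-5-methylphenyl]pentan-1-one (CNP0210501.0)
Conditions: H2 (1 atm), 10% Pd/C, EtOAc–MeOH, rt; filtration and concentration under argon
Reagents that add atoms: none
Why: catalytic hydrogenolysis of the five benzyl aryl ethers under neutral conditions, which leaves the diarylmethane C–C bonds and the two conjugated, hydrogen-bonded aryl ketones untouched.

**Compound list**

1 | 2-methylphloroglucinol (2-methylbenzene-1,3,5-triol) | Cc1c(O)cc(O)cc1O | starting material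
2 | butanoyl chloride | CCCC(Cl)=O | starting material
3 | 1-(2,4,6-trihydroxy-3-methylphenyl)butan-1-one | CCCC(=O)c1c(O)cc(O)c(C)c1O | intermediate
4 | 1-(2,6-dihydroxy-4-methoxy-3-methylphenyl)butan-1-one (aspidinol) | CCCC(=O)c1c(O)cc(OC)c(C)c1O | intermediate
5 | 1-{3-[(dimethylamino)methyl]-2,6-dihydroxy-4-methoxy-5-methylphenyl}butan-1-one | CCCC(=O)c1c(O)c(CN(C)C)c(OC)c(C)c1O | intermediate
6 | 2-butanoyl-3-hydroxy-5-methoxy-4-methyl-6-methylidenecyclohexa-2,4-dien-1-one (ortho-quinone methide, not isolated) | C=C1C(=O)C(C(=O)CCC)=C(O)C(C)=C1OC | intermediate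
7 | 1-{2,6-dihydroxy-4-methoxy-3-methyl-5-[(2,4,6-trihydroxy-3-methylphenyl)methyl]phenyl}butan-1-one | CCCC(=O)c1c(O)c(Cc2c(O)cc(O)c(C)c2O)c(OC)c(C)c1O | intermediate
8 | 1-{2,6-dihydroxy-4-methoxy-3-methyl-5-[(2,4,6-trihydroxy-3-iodo-5-methylphenyl)methyl]phenyl}butan-1-one | CCCC(=O)c1c(O)c(Cc2c(O)c(I)c(O)c(C)c2O)c(OC)c(C)c1O | intermediate
9 | 1-[2,6-bis(benzyloxy)-4-methoxy-3-methyl-5-{[2,4,6-tris(benzyloxy)-3-iodo-5-methylphenyl]methyl}phenyl]butan-1-one | Ic1c(OCc2ccccc2)c(C)c(OCc2ccccc2)c(Cc2c(OCc3ccccc3)c(C(=O)CCC)c(OCc3ccccc3)c(C)c2OC)c1OCc1ccccc1 | intermediate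
10 | but-1-ene | C=CCC | starting material
11 | 9-borabicyclo[3.3.1]nonane | B1C2CCCC1CCC2 | starting material
12 | 9-butyl-9-borabicyclo[3.3.1]nonane | CCCCB1C2CCCC1CCC2 | intermediate
13 | carbon monoxide | [C-]#[O+] | starting material
14 | 1-[2,4,6-tris(benzyloxy)-3-{[2,4-bis(benzyloxy)-3-butanoyl-6-methoxy-5-methylphenyl]methyl}-5-methylphenyl]pentan-1-one | CCCCC(=O)c1c(OCc2ccccc2)c(C)c(OCc2ccccc2)c(Cc2c(OCc3ccccc3)c(C(=O)CCC)c(OCc3ccccc3)c(C)c2OC)c1OCc1ccccc1 | intermediate
15 | 1-[3-(3-butanoyl-2,4-dihydroxy-6-methoxy-5-methylbenzyl)-2,4,6-trihydroxy-5-methylphenyl]pentan-1-one | CCCCC(=O)c1c(O)c(C)c(O)c(Cc2c(O)c(C(=O)CCC)c(O)c(C)c2OC)c1O | target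

**Step count**

Total: 9 steps. Longest linear sequence: 8 steps (steps 1–6, 8, 9); step 7 is a one-step side branch.

**Steps most likely to fail**

Step 8. Transmetalation of the alkylborane at the crowded aroylpalladium may be slow, so that hydrodeiodination, direct butyl transfer without CO, or β-hydride loss overtakes ketone formation. The fallback sets out from 9 and replaces the borane with a terminal alkyne, which has no β-hydrogen and needs no boron-to-palladium transfer. A copper-free carbonylative Sonogashira coupling of 9 with CO 13 and but-1-yne (PdCl2(PPh3)2, Et3N, THF, CO 1–5 bar, rt to 50 °C) should give the ynone 1-[2,4,6-tris(benzyloxy)-3-{[2,4-bis(benzyloxy)-3-butanoyl-6-methoxy-5-methylphenyl]methyl}-5-methylphenyl]pent-2-yn-1-one F1. Hydrogenation over 10% Pd/C under H2 then saturates the triple bond and cleaves the five benzyl ethers in one operation, coming back to the route at 15.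

Step 6. Etherification of the chelated, doubly flanked phenols may stop short, and C-benzylation with dearomatisation of ring A or loss of iodine may compete. The fallback sets out from 8 and uses a hard alkoxymethyl electrophile that alkylates on oxygen only and is still removed by hydrogen. Benzyl chloromethyl ether with NaH in DMF at 0 °C should give 1-[2,6-bis(benzyloxymethoxy)-4-methoxy-3-methyl-5-{[2,4,6-tris(benzyloxymethoxy)-3-iodo-5-methylphenyl]methyl}phenyl]butan-1-one F2. Carbonylative coupling of F2 with 12 and 13 under the conditions of step 8 should give 1-[2,4,6-tris(benzyloxymethoxy)-3-{[2,4-bis(benzyloxymethoxy)-3-butanoyl-6-methoxy-5-methylphenyl]methyl}-5-methylphenyl]pentan-1-one F3. Hydrogenolysis (H2, 10% Pd/C, EtOAc–MeOH) cleaves the five benzyloxymethyl acetals with loss of toluene and formaldehyde; since both rings of the product are fully substituted, the formaldehyde cannot add to carbon. The fallback comes back to the route at 15.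

Step 4. A second quinone methide may alkylate ring A of the product (trimer formation), and the Mannich base may decompose at the temperature needed to expel the amine. The fallback sets out from 5 and turns the amine into a better leaving group so that the quinone methide forms at room temperature. Methyl iodide in THF at rt should give 1-(3-butanoyl-2,4-dihydroxy-6-methoxy-5-methylphenyl)-N,N,N-trimethylmethanaminium iodide F4. With NaHCO3 and excess 1 in aqueous THF–MeOH at rt to 40 °C, F4 loses trimethylamine to the same ortho-quinone methide 6, which is trapped by 1, coming back to the route at 7.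

**Further compounds**

F1 | step 8 | 1-[2,4,6-tris(benzyloxy)-3-{[2,4-bis(benzyloxy)-3-butanoyl-6-methoxy-5-methylphenyl]methyl}-5-methylphenyl]pent-2-yn-1-one | CCC#CC(=O)c1c(OCc2ccccc2)c(C)c(OCc2ccccc2)c(Cc2c(OCc3ccccc3)c(C(=O)CCC)c(OCc3ccccc3)c(C)c2OC)c1OCc1ccccc1
F2 | step 6 | 1-[2,6-bis(benzyloxymethoxy)-4-methoxy-3-methyl-5-{[2,4,6-tris(benzyloxymethoxy)-3-iodo-5-methylphenyl]methyl}phenyl]butan-1-one | Ic1c(OCOCc2ccccc2)c(C)c(OCOCc2ccccc2)c(Cc2c(OCOCc3ccccc3)c(C(=O)CCC)c(OCOCc3ccccc3)c(C)c2OC)c1OCOCc1ccccc1
F3 | step 6 | 1-[2,4,6-tris(benzyloxymethoxy)-3-{[2,4-bis(benzyloxymethoxy)-3-butanoyl-6-methoxy-5-methylphenyl]methyl}-5-methylphenyl]pentan-1-one | CCCCC(=O)c1c(OCOCc2ccccc2)c(C)c(OCOCc2ccccc2)c(Cc2c(OCOCc3ccccc3)c(C(=O)CCC)c(OCOCc3ccccc3)c(C)c2OC)c1OCOCc1ccccc1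
F4 | step 4 | 1-(3-butanoyl-2,4-dihydroxy-6-methoxy-5-methylphenyl)-N,N,N-trimethylmethanaminium iodide | CCCC(=O)c1c(O)c(C[N+](C)(C)C)c(OC)c(C)c1O.[I-]
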